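**Retrosynthetic overview**
1. Target ⇒ one achiral precursor, a 2-(quinonyloxy)-5-hydroxy-3,4-bis(1,1-dimethylallyloxy)benzoic acid. In the forward sense a single operation (reagent-controlled dearomative Claisen shift, intramolecular Diels–Alder, oxa-Michael lactonization) closes three rings and sets all six stereocentres.
2. That quinone acid ⇒ ring C hydroquinone acid + ring A chloro-chromenequinone (carboxylate addition–elimination, then shift of the quinone from the carboxyl oxygen to the neighbouring phenol oxygen).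
3. Ring A piece ⇒ 2,6-dimethoxy-1,4-benzoquinone + prenal (oxa-[3+3] annulation makes the pyran) + prenyl acetate (C-prenylation).
4. Ring C piece ⇒ methyl 2,3,4-trihydroxybenzoate + a 1,1-dimethylallyl carbonate (two O-allylations), then para-oxidation of the remaining phenol.
5. Ring order: pyran first, on the bought quinone ring A (aromatic ring C is bought); in the last step the tetrahydrofuran and the second ring of the bicyclo[2.2.2]octene form together, then the 1,3-dioxan-4-one.

Assumption: the natural configuration at the spiro ketal carbon and at the neighbouring CH(prenyl) carbon is the thermodynamically favoured one relative to the cage, since both centres can equilibrate (reversible oxa-Michael ring closure, enolization).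

**Route**

Step 1
Reactants: 1 2,6-dimethoxy-1,4-benzoquinone
Product: 2 2-hydroxy-6-methoxy-1,4-benzoquinone
Conditions: NaOH (2.2 equiv), H2O/THF, 0 to 23 °C; then 1 M HCl
Reagents that add atoms: sodium hydroxide, [Na+].[OH-]
Why: Hydroxide adds to the methoxy-bearing carbon of the vinylogous ester and expels methoxide (addition–elimination, vinylogous saponification), and the hydroxyquinone anion so formed is too electron-rich for the second methoxy group to follow; no stereocentre.

Step 2
Reactants: 2 2-hydroxy-6-methoxy-1,4-benzoquinone; 3 3-methylbut-2-enal (prenal)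
Product: 5 7-hydroxy-2,2-dimethyl-2H-chromene-5,8-dione, via methoxychromenequinone 4 (not isolated)
Conditions: 3 (1.5 equiv), ethylenediammonium diacetate (10 mol %), toluene, 80 °C; evaporate; then NaOH (2.5 equiv), THF/H2O, 0 to 23 °C; 1 M HCl
Reagents that add atoms: sodium hydroxide, [Na+].[OH-]
Why: Knoevenagel condensation at the only nucleophilic ring carbon (between C–OH and C=O) and 6π oxa-electrocyclization of the resulting 1-oxatriene give the 2H-pyran (formal oxa-[3+3] annulation, as in the hydroxynaphthoquinone to pyranonaphthoquinone series), and the unhindered methoxy vinylogous ester is then saponified as in step 1; no stereocentre.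

Step 3
Reactants: 5 7-hydroxy-2,2-dimethyl-2H-chromene-5,8-dione; 6 3-methylbut-2-en-1-yl acetate (prenyl acetate)
Product: 7 7-hydroxy-2,2-dimethyl-6-(3-methylbut-2-en-1-yl)-2H-chromene-5,8-dione
Conditions: 6 (1.2 equiv), Pd(PPh3)4 (5 mol %), THF, 50 °C
Reagents that add atoms: none
Why: Tsuji–Trost allylation: acetate released on ionization deprotonates the hydroxyquinone (a vinylogous carboxylic acid), whose only free ring carbon attacks the unsubstituted end of the prenyl–palladium complex, O-allylation being reversible under these conditions (the lapachol synthesis from 2-hydroxy-1,4-naphthoquinone is the model); no stereocentre.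

Step 4
Reactants: 8 2-methylbut-3-en-2-ol
Product: 9 tert-butyl 2-methylbut-3-en-2-yl carbonate
Conditions: n-BuLi (1.0 equiv), THF, −78 to 0 °C; Boc2O (1.05 equiv), 0 to 23 °C; H2O
Reagents that add atoms: di-tert-butyl dicarbonate, CC(C)(C)OC(=O)OC(=O)OC(C)(C)C
Why: The lithium alkoxide of the tertiary allylic alcohol is acylated by Boc2O (alkoxycarbonylation); no stereocentre.

Step 5
Reactants: 10 methyl 2,3,4-trihydroxybenzoate; 9 tert-butyl 2-methylbut-3-en-2-yl carbonate
Product: 11 methyl 2-hydroxy-3,4-bis[(2-methylbut-3-en-2-yl)oxy]benzoate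
Conditions: 9 (2.3 equiv), Pd(PPh3)4 (5 mol %), THF, 0 °C
Reagents that add atoms: none
Why: Tsuji–Trost O-allylation under kinetic control puts each phenoxide on the substituted end of the allyl–palladium complex (tertiary 1,1-dimethylallyl aryl ethers), while the 2-OH, hydrogen-bonded to the ester and flanked on both sides, stays free; no stereocentre.

Step 6
Reactants: 11 methyl 2-hydroxy-3,4-bis[(2-methylbut-3-en-2-yl)oxy]benzoate
Product: 13 methyl 2,5-dihydroxy-3,4-bis[(2-methylbut-3-en-2-yl)oxy]benzoate, via quinone ester 12 (not isolated)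
Conditions: (KSO3)2NO (2.5 equiv), KH2PO4 (aq.)/acetone, 0 °C; then Na2S2O4 (aq.), 0 °C
Reagents that add atoms: potassium nitrosodisulfonate (KSO3)2NO, [K+].[K+].[O]N(S(=O)(=O)[O-])S(=O)(=O)[O-]
Why: Teuber oxidation: the nitroxyl radical removes the phenolic hydrogen and a second equivalent couples at the only free para carbon to give the para-quinone, which Na2S2O4 reduces at once to the hydroquinone before its allyl vinyl ether units can rearrange; no stereocentre.

Step 7
Reactants: 13 methyl 2,5-dihydroxy-3,4-bis[(2-methylbut-3-en-2-yl)oxy]benzoate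
Product: 14 2,5-dihydroxy-3,4-bis[(2-methylbut-3-en-2-yl)oxy]benzoic acid
Conditions: LiOH (4 equiv), THF/H2O (degassed), 23–40 °C; then 1 M HCl to pH 3, 0 °C
Reagents that add atoms: lithium hydroxide, [Li+].[OH-]
Why: Ester saponification (acyl substitution), which the base-stable tertiary allyl aryl ethers survive, air being excluded to keep the hydroquinone reduced; no stereocentre.

Step 8
Reactants: 7 7-hydroxy-2,2-dimethyl-6-(3-methylbut-2-en-1-yl)-2H-chromene-5,8-dione; 14 2,5-dihydroxy-3,4-bis[(2-methylbut-3-en-2-yl)oxy]benzoic acid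
Product: 17 2-{[2,2-dimethyl-6-(3-methylbut-2-en-1-yl)-5,8-dioxo-5,8-dihydro-2H-chromen-7-yl]oxy}-5-hydroxy-3,4-bis[(2-methylbut-3-en-2-yl)oxy]benzoic acid, via chloroquinone 15 (not isolated), via acyloxyquinone 16 (not isolated)
Conditions: 7, NaH (1.0 equiv), THF, 0 °C; (COCl)2 (1.05 equiv), DMF (cat.), 0 to 23 °C; evaporate; then 14 (1.0 equiv), NaHCO3 (1.0 equiv), DMF, 0 to 23 °C
Reagents that add atoms: none
Why: The hydroxyquinone becomes its vinylogous acid chloride, the carboxylate of 14 (the only anion NaHCO3 can form) displaces chloride by addition–elimination, and in the resulting vinylogous mixed anhydride the neighbouring 2-OH attacks the same quinone carbon through a six-membered addition–elimination that releases the carboxylic acid (vinylogous acyl transfer to a phenol), which the distant 5-OH cannot do; no stereocentre.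

Step 9
Reactants: 17 2-{[2,2-dimethyl-6-(3-methylbut-2-en-1-yl)-5,8-dioxo-5,8-dihydro-2H-chromen-7-yl]oxy}-5-hydroxy-3,4-bis[(2-methylbut-3-en-2-yl)oxy]benzoic acid
Product: 20 CNP0222516.1 (spiro ketal lactone), via dienone acid 18 (not isolated), via caged quinone acid 19 (not isolated)
Conditions: enantiopure C2-symmetric TsNHCH(Ph)CH(Ph)NHTs (2.2 equiv, of the sense that gives (3R)-18), BBr3 (2.2 equiv), CH2Cl2, 23 °C, evaporate; then 17, Et3N (2.2 equiv), CH2Cl2, −78 to −20 °C, then 23 °C; pH 7 buffer; citric acid (aq.)/THF, 23 °C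
Reagents that add atoms: none
Why: Proposed new method: the chiral bromoborane made from the bis-sulfonamide binds the ring C phenol oxygen (and the acid) and chelates the adjacent tertiary allyl ether oxygen, so a charge-accelerated [3,3] shift (aromatic Claisen rearrangement) sends the allyl terminus to one face of the ortho carbon that already carries the other ether and fixes that quaternary centre as R; the dienone cannot rearomatize and is trapped by intramolecular Diels–Alder addition of the remaining 1,1-dimethylallyl ether, whose short tether dictates the other three cage centres; on acidic work-up the freed acid adds to the alkoxyquinone (oxa-Michael) and the spiro carbon and the CH(prenyl) carbon settle reversibly into the more stable arrangement; the closest known reactions are the boron-mediated enantioselective Claisen rearrangement of catechol monoallyl ethers and the thermal Claisen/Diels–Alder cascade of catechol bis(1,1-dimethylallyl) ethers.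

**Compound list**

1 | 2,6-dimethoxy-1,4-benzoquinone | COC1=CC(=O)C=C(OC)C1=O | starting material
2 | 2-hydroxy-6-methoxy-1,4-benzoquinone | COC1=CC(=O)C=C(O)C1=O | intermediate
3 | 3-methylbut-2-enal (prenal) | CC(C)=CC=O | starting material
4 | 7-methoxy-2,2-dimethyl-2H-chromene-5,8-dione | COC1=CC(=O)C2=C(OC(C)(C)C=C2)C1=O | intermediate
5 | 7-hydroxy-2,2-dimethyl-2H-chromene-5,8-dione | OC1=CC(=O)C2=C(OC(C)(C)C=C2)C1=O | intermediate
6 | 3-methylbut-2-en-1-yl acetate (prenyl acetate) | CC(=O)OCC=C(C)C | starting material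
7 | 7-hydroxy-2,2-dimethyl-6-(3-methylbut-2-en-1-yl)-2H-chromene-5,8-dione | OC1=C(CC=C(C)C)C(=O)C2=C(OC(C)(C)C=C2)C1=O | intermediate
8 | 2-methylbut-3-en-2-ol | CC(C)(O)C=C | starting material
9 | tert-butyl 2-methylbut-3-en-2-yl carbonate | CC(C)(C)OC(=O)OC(C)(C)C=C | intermediate
10 | methyl 2,3,4-trihydroxybenzoate | COC(=O)c1ccc(O)c(O)c1O | starting material
11 | methyl 2-hydroxy-3,4-bis[(2-methylbut-3-en-2-yl)oxy]benzoate | COC(=O)c1ccc(OC(C)(C)C=C)c(OC(C)(C)C=C)c1O | intermediate
12 | methyl 4,5-bis[(2-methylbut-3-en-2-yl)oxy]-3,6-dioxocyclohexa-1,4-diene-1-carboxylate | COC(=O)C1=CC(=O)C(OC(C)(C)C=C)=C(OC(C)(C)C=C)C1=O | intermediate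
13 | methyl 2,5-dihydroxy-3,4-bis[(2-methylbut-3-en-2-yl)oxy]benzoate | COC(=O)c1cc(O)c(OC(C)(C)C=C)c(OC(C)(C)C=C)c1O | intermediate
14 | 2,5-dihydroxy-3,4-bis[(2-methylbut-3-en-2-yl)oxy]benzoic acid | OC(=O)c1cc(O)c(OC(C)(C)C=C)c(OC(C)(C)C=C)c1O | intermediate
15 | 7-chloro-2,2-dimethyl-6-(3-methylbut-2-en-1-yl)-2H-chromene-5,8-dione | ClC1=C(CC=C(C)C)C(=O)C2=C(OC(C)(C)C=C2)C1=O | intermediate
16 | 2,2-dimethyl-6-(3-methylbut-2-en-1-yl)-5,8-dioxo-5,8-dihydro-2H-chromen-7-yl 2,5-dihydroxy-3,4-bis[(2-methylbut-3-en-2-yl)oxy]benzoate | O=C(OC1=C(CC=C(C)C)C(=O)C2=C(OC(C)(C)C=C2)C1=O)c1cc(O)c(OC(C)(C)C=C)c(OC(C)(C)C=C)c1O | intermediate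
17 | 2-{[2,2-dimethyl-6-(3-methylbut-2-en-1-yl)-5,8-dioxo-5,8-dihydro-2H-chromen-7-yl]oxy}-5-hydroxy-3,4-bis[(2-methylbut-3-en-2-yl)oxy]benzoic acid (achiral) | OC(=O)c1cc(O)c(OC(C)(C)C=C)c(OC(C)(C)C=C)c1OC1=C(CC=C(C)C)C(=O)C2=C(OC(C)(C)C=C2)C1=O | intermediate
18 | dienone acid: (3R)-2-{[2,2-dimethyl-6-(3-methylbut-2-en-1-yl)-5,8-dioxo-5,8-dihydro-2H-chromen-7-yl]oxy}-5-hydroxy-3-[(2-methylbut-3-en-2-yl)oxy]-3-(3-methylbut-2-en-1-yl)-4-oxocyclohexa-1,5-diene-1-carboxylic acid | C=CC(C)(C)O[C@@]1(CC=C(C)C)C(=O)C(O)=CC(C(=O)O)=C1OC2=C(CC=C(C)C)C(=O)C3=C(OC(C)(C)C=C3)C2=O | intermediate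
19 | caged quinone acid: ring-opened form of 20 (free CO2H on the cage alkene carbon, chromenequinon-7-yl on the bridgehead oxygen); bicyclo[2.2.2]octenone cage with fused tetrahydrofuran, bridgehead C–OH (R), ring-fusion CH (S), C(prenyl)–O carbon (R), quinonyloxy-bearing bridgehead (S) | OC(=O)C1=C[C@]3(O)C[C@H]4C(C)(C)O[C@@](CC=C(C)C)(C3=O)[C@@]14OC5=C(CC=C(C)C)C(=O)C6=C(OC(C)(C)C=C6)C5=O | intermediate
20 | CNP0222516.1: spiro 1,3-dioxan-4-one ketal lactone; spiro carbon (S), ring A CH(prenyl) (S), cage centres as in 19 | CC(C)=CC[C@H]1C(=O)C2=C(OC(C)(C)C=C2)C(=O)[C@@]12OC(=O)C1=C[C@]3(O)C[C@H]4C(C)(C)O[C@@](CC=C(C)C)(C3=O)[C@@]14O2 | target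

**Totals**

Total step count: 9. Longest linear sequence: 6 (steps 4, 5, 6, 7, 8, 9).

**Steps most likely to fail, with fallbacks**

Step 9 is the least secured. The boron-bound tertiary allyl ether may ionize instead of rearranging, and neither the level nor the sense of induction is secured by precedent (the enantiomer of the reagent has to be chosen so that the R centre is formed). A further open point is whether 19 closes to 20 under mild acid; it is taken to do so because the natural product is isolated in the closed form. The fallback sets out from 17, uses no chiral reagent and runs the same sequence thermally (toluene, 110 °C, then dilute acid). Both mirror-image series then form: besides 18, 19 and 20 the flask holds the mirror-image dienone acid F1, the mirror-image caged quinone acid F2 and the mirror-image target F3. The racemate is resolved by preparative chromatography on a chiral stationary phase, which comes back to the route at 20.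

Step 8 may suffer from the free 5-OH of 14 competing for the chloroquinone or for the mixed anhydride, which would give oligomers or the wrong aryl ether. The fallback sets out from 13 and masks that phenol before the union. Silylation of the unchelated 5-OH (iPr3SiCl, imidazole, DMF) gives methyl 2-hydroxy-3,4-bis[(2-methylbut-3-en-2-yl)oxy]-5-[(triisopropylsilyl)oxy]benzoate F4. Saponification with LiOH gives the corresponding acid F5. Coupling with 15 as in step 8 passes through the silylated acyloxyquinone F6 to the 5-O-silyl ether of 17 F7. Bu4NF/AcOH in THF at 0 °C then removes the silyl group, and the route is rejoined at 17.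

Step 6 asks Fremy's salt to oxidize a hydrogen-bonded, doubly flanked phenol, and the quinone 12 is thermally fragile. The fallback sets out from 9 and bought methyl 3,4,5-trihydroxybenzoate F8. Two-fold O-allylation with Pd(PPh3)4 (the 4-OH first, then one of the equivalent outer hydroxyls; mono- and tri-ethers are separated) gives methyl 3-hydroxy-4,5-bis[(2-methylbut-3-en-2-yl)oxy]benzoate F9. Its unchelated phenol is oxidized by (KSO3)2NO at the free para carbon, next to the ester, to the same quinone ester, so the route is rejoined at 12.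

**Further compounds**

F1 | step 9 | mirror-image dienone acid (ent-18) | C=CC(C)(C)O[C@]1(CC=C(C)C)C(=O)C(O)=CC(C(=O)O)=C1OC2=C(CC=C(C)C)C(=O)C3=C(OC(C)(C)C=C3)C2=O
F2 | step 9 | mirror-image caged quinone acid (ent-19) | OC(=O)C1=C[C@@]3(O)C[C@@H]4C(C)(C)O[C@](CC=C(C)C)(C3=O)[C@]14OC5=C(CC=C(C)C)C(=O)C6=C(OC(C)(C)C=C6)C5=O
F3 | step 9 | mirror-image target (ent-20) | CC(C)=CC[C@@H]1C(=O)C2=C(OC(C)(C)C=C2)C(=O)[C@]12OC(=O)C1=C[C@@]3(O)C[C@@H]4C(C)(C)O[C@](CC=C(C)C)(C3=O)[C@]14O2
F4 | step 8 | methyl 2-hydroxy-3,4-bis[(2-methylbut-3-en-2-yl)oxy]-5-[(triisopropylsilyl)oxy]benzoate | COC(=O)c1cc(O[Si](C(C)C)(C(C)C)C(C)C)c(OC(C)(C)C=C)c(OC(C)(C)C=C)c1O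
F5 | step 8 | 2-hydroxy-3,4-bis[(2-methylbut-3-en-2-yl)oxy]-5-[(triisopropylsilyl)oxy]benzoic acid | OC(=O)c1cc(O[Si](C(C)C)(C(C)C)C(C)C)c(OC(C)(C)C=C)c(OC(C)(C)C=C)c1O
F6 | step 8 | silylated acyloxyquinone (5-O-triisopropylsilyl ether of 16) | O=C(OC1=C(CC=C(C)C)C(=O)C2=C(OC(C)(C)C=C2)C1=O)c1cc(O[Si](C(C)C)(C(C)C)C(C)C)c(OC(C)(C)C=C)c(OC(C)(C)C=C)c1O
F7 | step 8 | 5-O-triisopropylsilyl ether of 17 | OC(=O)c1cc(O[Si](C(C)C)(C(C)C)C(C)C)c(OC(C)(C)C=C)c(OC(C)(C)C=C)c1OC1=C(CC=C(C)C)C(=O)C2=C(OC(C)(C)C=C2)C1=O
F8 | step 6 | methyl 3,4,5-trihydroxybenzoate (methyl gallate) | COC(=O)c1cc(O)c(O)c(O)c1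
F9 | step 6 | methyl 3-hydroxy-4,5-bis[(2-methylbut-3-en-2-yl)oxy]benzoate | COC(=O)c1cc(O)c(OC(C)(C)C=C)c(OC(C)(C)C=C)c1
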